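**Assumption:** the target SMILES has no stereocentre or stereodescriptor, and the 18-membered ring is conformationally mobile. Marchantin I is therefore treated as achiral, and no enantioselective step is needed.

## Retrosynthetic overview
1. Target ⇐ macrocyclic bis-stilbene benzyl ether 10. One hydrogenation saturates both bridges and removes the benzyl group.
2. 10 ⇐ open-chain dialdehyde 9. An intramolecular McMurry coupling forms the A–B bridge and is the only ring-forming step (18-membered macrocycle).
3. 9 ⇐ Heck coupling (C–D bridge) of the B–C styrene 5 with the A–D aryl iodide 8.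
4. 5 and 8 ⇐ two SNAr diaryl ether formations. The aldehydes that activate the fluorides are the same ones later coupled in the McMurry step.
5. All four arene rings are purchased. Ring C comes from 4-benzyloxy-3-hydroxybenzaldehyde after methylenation.

## Route

**Step 1**
Reactants: 1, 4-(benzyloxy)-3-hydroxybenzaldehyde; 2, methyltriphenylphosphonium bromide
Product: 3, 2-(benzyloxy)-5-ethenylphenol
Conditions: MePPh3Br (2.5 equiv), KOtBu (2.4 equiv), THF, 0 °C → rt; aq NH4Cl work-up
Reagents that add atoms: methyltriphenylphosphonium bromide (2), C[P+](c1ccccc1)(c1ccccc1)c1ccccc1.[Br-] (delivers CH2)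
Why: This is a Wittig methylenation in which one equivalent of ylide deprotonates the phenol; the phenoxide is meta to the CHO, so it does not deactivate it. No stereocentre is formed.

**Step 2**
Reactants: 3, 2-(benzyloxy)-5-ethenylphenol; 4, 4-fluorobenzaldehyde
Product: 5, 4-[2-(benzyloxy)-5-ethenylphenoxy]benzaldehyde
Conditions: K2CO3 (2 equiv), BHT (cat.), DMF, 100 °C, Ar
Reagents that add atoms: 4-fluorobenzaldehyde (4), O=Cc1ccc(F)cc1
Why: This is an SNAr in which the para-formyl group activates fluoride displacement by the phenoxide, while base, inert atmosphere and BHT keep the styrene from polymerising.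

**Step 3**
Reactants: 6, 2-fluoro-5-methoxybenzaldehyde; 7, 3-iodophenol
Product: 8, 2-(3-iodophenoxy)-5-methoxybenzaldehyde
Conditions: K2CO3 (2 equiv), DMA, 140 °C
Reagents that add atoms: 2-fluoro-5-methoxybenzaldehyde (6), COc1ccc(F)c(C=O)c1; 3-iodophenol (7), Oc1cccc(I)c1
Why: This is an SNAr activated by the ortho-formyl group, run hotter because the para-OMe is deactivating; the aryl iodide is inert without a metal catalyst.

**Step 4**
Reactants: 5, B–C styrene aldehyde; 8, A–D iodo aldehyde
Product: 9, 2-[3-[(E)-2-[4-(benzyloxy)-3-(4-formylphenoxy)phenyl]ethenyl]phenoxy]-5-methoxybenzaldehyde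
Conditions: Pd(OAc)2 (5 mol %), P(o-tol)3 (10 mol %), Et3N, DMF, 90 °C
Reagents that add atoms: none beyond 5 and 8 (HI is lost)
Why: This is a Mizoroki–Heck coupling of an aryl iodide with a terminal styrene, giving the E-stilbene. Both aldehydes and the benzyl ether are tolerated, and the alkene geometry is erased in step 6.

**Step 5**
Reactants: 9, dialdehyde
Product: 10, 18-membered macrocyclic bis-stilbene benzyl ether (C/D alkene E; new A/B alkene as an E/Z mixture)
Conditions: TiCl4 (10 equiv), Zn (20 equiv), pyridine, THF, reflux; 9 added by syringe pump over 20 h (final about 2 mM); aq K2CO3 work-up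
Reagents that add atoms: none (two O atoms are lost)
Why: This is an intramolecular McMurry coupling under pseudo-high dilution.
- Marchantin-type natural macrocycles containing a trans-stilbene bridge (the ptychantols) suggest the ring can accommodate the E alkene.
- Aryl ethers and the stilbene survive low-valent titanium.
- Any incidental loss of the benzyl group is harmless, because step 6 removes it anyway.

**Step 6**
Reactants: 10, macrocyclic bis-stilbene
Product: 11, marchantin I
Conditions: H2 (1 atm), 10 % Pd/C, EtOAc–MeOH 1:1, rt
Reagents that add atoms: none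
Why: This is a catalytic hydrogenation of both stilbene alkenes with simultaneous hydrogenolysis of the aryl benzyl ether; the diaryl ethers and OMe are untouched, and no stereocentre is created.

## Route check
- **Ring A:** CHO at C1, OAr at C2 and OMe at C5, so OMe is para to the ether oxygen and meta to the bridge, as in the target.
- **Ring B:** 1,4-disubstituted.
- **Ring C:** the bridge is para to OH (carried as OBn) and meta to OAr.
- **Ring D:** 1,3-disubstituted.
- **Macrocycle size:** 2 + 2 + 4 + 1 + 3 + 2 + 3 + 1 = 18 atoms.
- **Formulae:** 9 is C36H28O6, 10 is C36H28O4 and 11 is C29H26O4, which matches the target SMILES.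

## Compound list
1 | 4-(benzyloxy)-3-hydroxybenzaldehyde | O=Cc1ccc(OCc2ccccc2)c(O)c1 | starting material
2 | methyltriphenylphosphonium bromide | C[P+](c1ccccc1)(c1ccccc1)c1ccccc1.[Br-] | starting material
3 | 2-(benzyloxy)-5-ethenylphenol | C=Cc1ccc(OCc2ccccc2)c(O)c1 | intermediate
4 | 4-fluorobenzaldehyde | O=Cc1ccc(F)cc1 | starting material
5 | 4-[2-(benzyloxy)-5-ethenylphenoxy]benzaldehyde | C=Cc1ccc(OCc2ccccc2)c(Oc2ccc(C=O)cc2)c1 | intermediate
6 | 2-fluoro-5-methoxybenzaldehyde | COc1ccc(F)c(C=O)c1 | starting material
7 | 3-iodophenol | Oc1cccc(I)c1 | starting material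
8 | 2-(3-iodophenoxy)-5-methoxybenzaldehyde | COc1ccc(Oc2cccc(I)c2)c(C=O)c1 | intermediate
9 | (E)-stilbene dialdehyde (open-chain A–O–D–CH=CH–C–O–B) | COc1ccc(Oc2cccc(/C=C/c3ccc(OCc4ccccc4)c(Oc4ccc(C=O)cc4)c3)c2)c(C=O)c1 | intermediate
10 | O-benzyl tetradehydromarchantin I (macrocyclic bis-stilbene; A/B alkene E/Z) | COc1ccc2c(c1)C=Cc1ccc(cc1)Oc1cc(ccc1OCc1ccccc1)/C=C/c1cccc(c1)O2 | intermediate
11 | marchantin I | COc1ccc2c(c1)CCc1ccc(cc1)Oc1cc(ccc1O)CCc1cccc(c1)O2 | target

## Summary
Total steps: 6. Longest linear sequence: 5 (1 → 3 → 5 → 9 → 10 → 11).

If compound 1 is not in stock, it can be made in one extra step from 3,4-dihydroxybenzaldehyde by selective 4-O-benzylation (BnBr, NaHCO3, NaI, DMF).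

**The three steps most likely to fail, with fallbacks**

1. **Step 5, McMurry macrocyclisation.** The risks are oligomers, arrest at the pinacol stage, and strain from two unsaturated bridges.
   - Fallback: abandon carbonyl–carbonyl coupling.
   - Reduce 9 to the diol with NaBH4 and convert it to the bis(bromomethyl) compound with PBr3.
   - Close the larger, less strained 19-membered cyclic sulfide with Na2S at high dilution.
   - Oxidise to the sulfone (H2O2/molybdate) and contract the ring by Ramberg–Bäcklund reaction to the same compound 10.
2. **Step 2, SNAr with a vinylphenol in hot carbonate.** The risk is polymerisation of the styrene.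
   - Fallback: reverse the Heck polarity so that no styrene is exposed to SNAr conditions.
   - Use 2-(benzyloxy)-5-bromophenol (from 5-bromosalicylaldehyde by benzylation, then Dakin oxidation) in the SNAr with 4.
   - Install the vinyl group on the A–D fragment afterwards by Suzuki vinylation of 8 with potassium vinyltrifluoroborate.
   - Heck coupling of these two partners gives the same compound 9.
3. **Step 3, SNAr on the OMe-deactivated fluoride.** The risks are low conversion and degradation of the aldehyde at 140 °C.
   - Fallback: invert the ether disconnection so that ring A is the phenol component.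
   - Carry out a Chan–Lam coupling of 2-hydroxy-5-methoxybenzaldehyde with 3-iodophenylboronic acid (Cu(OAc)2, pyridine, 4 Å MS, CH2Cl2, air, rt) to give 8.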